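**Strategy.** Ring C of the flavanone is cut at O1–C2 and C3–C4. The fragment O1–C8a–C4a–C4 of ring A is an ortho-quinone methide in its O-methyl oxocarbenium form; C2–C3 comes from the ring B styrene, made nucleophilic by the 4'-methoxy group para to C1'. One three-component hetero-[4+2] under a chiral Brønsted acid therefore joins a fully substituted salicylaldehyde (free 2-OH, two MOM ethers, two prenyl groups), trimethyl orthoformate and the prenylated styrene, closes the pyran ring and sets C2 as S; C4 arrives as a methyl ether, one oxidation level below the ketone.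

Key step: step 8

Remarks on the chemistry:
- The target is the (2S)-flavanone; the same sense at C2 in the 2,4-cis cycloadduct is (2S,4S). The free 2-OH of the salicylaldehyde becomes O1 and its C3 prenyl group becomes the C8 prenyl group.
- The sense of induction of the chiral acid cannot be predicted with certainty. The acid enantiomer that furnishes (2S,4S)-14 in a first screen is the one used.
- The C4 methyl ether is taken to the ketone by solvolysis and Dess–Martin oxidation, not by a quinone oxidant, because the molecule carries three benzylic-allylic CH2 groups on electron-rich rings.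

**Ring A fragment**

Step 1
Reactants: 1 2,4,6-trihydroxybenzaldehyde; 2 prenyl bromide (1-bromo-3-methylbut-2-ene)
Product: 3 2,4,6-trihydroxy-3,5-bis(3-methylbut-2-en-1-yl)benzaldehyde
Conditions: 2 (2.2 equiv), 10% aq KOH, 0 °C → rt; dilute HCl to pH 3
Reagents that add atoms: none
Why: C-alkylation of an acylphloroglucinol polyphenoxide in water is the classical entry to 3,5-diprenyl acylphloroglucinols, because hydrogen bonding to water blunts the oxygen nucleophiles and leaves C3 and C5 as the reactive sites; mono-, gem-di- and O-alkylated material is removed by chromatography.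

Step 2
Reactants: 3 2,4,6-trihydroxy-3,5-bis(3-methylbut-2-en-1-yl)benzaldehyde
Product: 4 2-hydroxy-4,6-bis(methoxymethoxy)-3,5-bis(3-methylbut-2-en-1-yl)benzaldehyde
Conditions: MOMCl (2.3 equiv), iPr2NEt, CH2Cl2, 0 °C → rt
Reagents that add atoms: chloromethyl methyl ether, COCCl
Why: Williamson-type O-alkylation protects the 4-OH and one of the two symmetry-equivalent ortho-OH groups, while the last OH stays free because it is locked in a hydrogen bond to the formyl group, as is usual for 2,4,6-trihydroxyaryl carbonyl compounds.

**Ring B fragment**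

Step 3
Reactants: 5 5-bromovanillin (3-bromo-4-hydroxy-5-methoxybenzaldehyde)
Product: 6 3-bromo-4,5-dihydroxybenzaldehyde
Conditions: BBr3 (2.5 equiv), CH2Cl2, −78 °C → rt; then H2O
Reagents that add atoms: none
Why: Lewis acid cleavage of the aryl methyl ether (BBr3 demethylation) is reliable on vanillin-type aldehydes and leaves the aryl bromide and the formyl group in place.

Step 4
Reactants: 6 3-bromo-4,5-dihydroxybenzaldehyde
Product: 7 3-bromo-5-hydroxy-4-methoxybenzaldehyde
Conditions: MeI (1.1 equiv), Li2CO3 (1.2 equiv), DMF, 40 °C
Reagents that add atoms: iodomethane, CI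
Why: Regioselective Williamson methylation works because the 4-OH, para to the formyl group and ortho to bromine, is the more acidic phenol, so the weak base forms and alkylates only that phenoxide, as known for 3,4-dihydroxybenzaldehydes.

Step 5
Reactants: 7 3-bromo-5-hydroxy-4-methoxybenzaldehyde
Product: 8 3-bromo-4-methoxy-5-(methoxymethoxy)benzaldehyde
Conditions: MOMCl (1.3 equiv), iPr2NEt, CH2Cl2, 0 °C → rt
Reagents that add atoms: chloromethyl methyl ether, COCCl
Why: Standard MOM ether formation protects the remaining phenol, which would otherwise be oxidised in step 10 and would bind the acid catalyst in step 8.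

Step 6
Reactants: 8 3-bromo-4-methoxy-5-(methoxymethoxy)benzaldehyde
Product: 9 4-methoxy-3-(methoxymethoxy)-5-(3-methylbut-2-en-1-yl)benzaldehyde
Conditions: Bu3SnCH2CH=CMe2 (1.3 equiv), Pd(PPh3)4 (5 mol%), DMF, 90 °C
Reagents that add atoms: tributyl(3-methylbut-2-en-1-yl)stannane, CCCC[Sn](CCCC)(CCCC)CC=C(C)C
Why: Stille coupling under zerovalent palladium transfers the prenyl group through its CH2 terminus to give the linear prenyl arene, the usual outcome for prenylstannanes with aryl bromides, and tolerates the aldehyde and the MOM ether.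

Step 7
Reactants: 9 4-methoxy-3-(methoxymethoxy)-5-(3-methylbut-2-en-1-yl)benzaldehyde
Product: 10 5-ethenyl-2-methoxy-1-(methoxymethoxy)-3-(3-methylbut-2-en-1-yl)benzene (4-methoxy-3-(methoxymethoxy)-5-prenylstyrene)
Conditions: Ph3PCH3Br (1.3 equiv), KOtBu (1.25 equiv), THF, 0 °C → rt
Reagents that add atoms: methyltriphenylphosphonium bromide, C[P+](c1ccccc1)(c1ccccc1)c1ccccc1.[Br-]
Why: Wittig methylenation of an aromatic aldehyde with the unstabilised ylide is dependable and gives the styrene, which is stored cold with a trace of BHT and used fresh.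

**Key step and endgame**

Step 8
Reactants: 4 2-hydroxy-4,6-bis(methoxymethoxy)-3,5-bis(3-methylbut-2-en-1-yl)benzaldehyde; 10 4-methoxy-3-(methoxymethoxy)-5-prenylstyrene; 11 trimethyl orthoformate
Product: 14 (2S,4S)-4-methoxy-2-[4-methoxy-3-(methoxymethoxy)-5-(3-methylbut-2-en-1-yl)phenyl]-5,7-bis(methoxymethoxy)-6,8-bis(3-methylbut-2-en-1-yl)chromane (2,4-cis), via dimethyl acetal 12 (not isolated), via oxocarbenium ion 13 (not isolated)
Conditions: the appropriate enantiomer of 3,3'-bis(2,4,6-triisopropylphenyl)-BINOL N-triflylphosphoramide (10 mol%), 10 (1.5 equiv), 11 (1.5 equiv), 5 Å MS, CH2Cl2, −40 → −20 °C; Et3N quench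
Reagents that add atoms: none
Why: Proposed new method: acid-catalysed acetal exchange turns 4 into acetal 12, which ionises to oxocarbenium ion 13 (an O-methylated ortho-quinone methide) held to the chiral phosphoramide anion by ion pairing and by a hydrogen bond from the C8a–OH; the styrene CH2 then adds to C4 and the C2 benzylic cation, stabilised by ring B, is captured by that phenol oxygen in an asynchronous inverse-demand hetero-[4+2]. The closest known reactions are the racemic acid-catalysed three-component synthesis of 4-methoxy-2-arylchromans from salicylaldehydes, orthoformates and styrenes, and chiral phosphoric acid-type cycloadditions of ortho-quinone methides generated in situ, including the intramolecular oxocarbenium variant; the enantioselective intermolecular case with a simple styrene is the unproven part. Ring C is closed intermolecularly as a [4+2] annulation, C3–C4 first and O1–C2 second as a six-membered capture of the cation by the phenol. C4 is set by the anion shielding one face of 13, and C2 is set in the ring closure inside the same ion pair through a chair-like arrangement with the aryl group equatorial and cis to the methoxy group, so the acid enantiomer fixes C2 as S. The step needs regioselectivity, which the polarity of the partners secures (nucleophilic CH2 to electrophilic C4), chemoselectivity for the styrene over three prenyl alkenes, secured by its unhindered terminal carbon, its benzylic cation and its excess, and an acid weak and cold enough to leave the MOM ethers and the phenol next to the C8 prenyl group untouched.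

Step 9
Reactants: 14 (2S,4S)-4-methoxyflavan with three MOM ethers and three prenyl groups
Product: 15 (2S)-2-[4-methoxy-3-(methoxymethoxy)-5-(3-methylbut-2-en-1-yl)phenyl]-5,7-bis(methoxymethoxy)-6,8-bis(3-methylbut-2-en-1-yl)chroman-4-ol (mixture of C4 epimers)
Conditions: CSA (10 mol%), THF/H2O (4:1), 0 °C → rt; Et3N quench
Reagents that add atoms: water, O
Why: SN1 solvolysis exchanges the C4 methyl ether for hydroxyl under mild acid because the C4 cation is a 2,4,6-trioxygenated benzylic cation (O1, O5 and O7 on ring A) that water in large excess captures, while the aryl MOM ethers and C2 are not touched and the C4 epimer mixture is irrelevant since C4 becomes sp2 in step 10.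

Step 10
Reactants: 15 (2S)-flavan-4-ol with three MOM ethers and three prenyl groups
Product: 16 (2S)-2-[4-methoxy-3-(methoxymethoxy)-5-(3-methylbut-2-en-1-yl)phenyl]-5,7-bis(methoxymethoxy)-6,8-bis(3-methylbut-2-en-1-yl)chroman-4-one
Conditions: DMP (1.3 equiv), pyridine (5 equiv), CH2Cl2, 0 °C → rt
Reagents that add atoms: none
Why: Dess–Martin oxidation of a secondary benzylic alcohol under pyridine buffering is neutral and leaves the prenyl alkenes, the MOM ethers and the C2 stereocentre alone, which a quinone oxidant could not guarantee here.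

Step 11
Reactants: 16 (2S)-flavanone with three MOM ethers and three prenyl groups
Product: 17 isoamoritin, (2S)-5,7-dihydroxy-2-[3-hydroxy-4-methoxy-5-(3-methylbut-2-en-1-yl)phenyl]-6,8-bis(3-methylbut-2-en-1-yl)chroman-4-one
Conditions: HCl (1 M in MeOH), rt → 40 °C
Reagents that add atoms: none
Why: Acid-catalysed acetal exchange with methanol removes the three MOM ethers as dimethoxymethane under the standard conditions for prenylated flavanones, and the low temperature and early stop keep the free phenols from adding to the neighbouring prenyl alkenes and keep C2 (S) from epimerising through ring opening.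

**Compound list**

1 | 2,4,6-trihydroxybenzaldehyde | O=Cc1c(O)cc(O)cc1O | starting material
2 | prenyl bromide (1-bromo-3-methylbut-2-ene) | CC(C)=CCBr | starting material
3 | 2,4,6-trihydroxy-3,5-bis(3-methylbut-2-en-1-yl)benzaldehyde | O=Cc1c(O)c(CC=C(C)C)c(O)c(CC=C(C)C)c1O | intermediate
4 | 2-hydroxy-4,6-bis(methoxymethoxy)-3,5-bis(3-methylbut-2-en-1-yl)benzaldehyde | O=Cc1c(O)c(CC=C(C)C)c(OCOC)c(CC=C(C)C)c1OCOC | intermediate
5 | 5-bromovanillin (3-bromo-4-hydroxy-5-methoxybenzaldehyde) | COc1cc(C=O)cc(Br)c1O | starting material
6 | 3-bromo-4,5-dihydroxybenzaldehyde | O=Cc1cc(O)c(O)c(Br)c1 | intermediate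
7 | 3-bromo-5-hydroxy-4-methoxybenzaldehyde | COc1c(O)cc(C=O)cc1Br | intermediate
8 | 3-bromo-4-methoxy-5-(methoxymethoxy)benzaldehyde | COCOc1cc(C=O)cc(Br)c1OC | intermediate
9 | 4-methoxy-3-(methoxymethoxy)-5-(3-methylbut-2-en-1-yl)benzaldehyde | COCOc1cc(C=O)cc(CC=C(C)C)c1OC | intermediate
10 | 5-ethenyl-2-methoxy-1-(methoxymethoxy)-3-(3-methylbut-2-en-1-yl)benzene | C=Cc1cc(CC=C(C)C)c(OC)c(OCOC)c1 | intermediate
11 | trimethyl orthoformate | COC(OC)OC | starting material
12 | 2-(dimethoxymethyl)-3,5-bis(methoxymethoxy)-4,6-bis(3-methylbut-2-en-1-yl)phenol (dimethyl acetal of 4) | COC(OC)c1c(O)c(CC=C(C)C)c(OCOC)c(CC=C(C)C)c1OCOC | intermediate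
13 | O-methyl oxocarbenium ion of 4 (O-methylated ortho-quinone methide, paired with the phosphoramide anion) | C[O+]=Cc1c(O)c(CC=C(C)C)c(OCOC)c(CC=C(C)C)c1OCOC | intermediate
14 | (2S,4S)-4-methoxy-2-[4-methoxy-3-(methoxymethoxy)-5-(3-methylbut-2-en-1-yl)phenyl]-5,7-bis(methoxymethoxy)-6,8-bis(3-methylbut-2-en-1-yl)chromane | CO[C@H]1C[C@@H](c2cc(CC=C(C)C)c(OC)c(OCOC)c2)Oc2c(CC=C(C)C)c(OCOC)c(CC=C(C)C)c(OCOC)c12 | intermediate
15 | (2S)-2-[4-methoxy-3-(methoxymethoxy)-5-(3-methylbut-2-en-1-yl)phenyl]-5,7-bis(methoxymethoxy)-6,8-bis(3-methylbut-2-en-1-yl)chroman-4-ol, C4 epimers | OC1C[C@@H](c2cc(CC=C(C)C)c(OC)c(OCOC)c2)Oc2c(CC=C(C)C)c(OCOC)c(CC=C(C)C)c(OCOC)c12 | intermediate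
16 | (2S)-2-[4-methoxy-3-(methoxymethoxy)-5-(3-methylbut-2-en-1-yl)phenyl]-5,7-bis(methoxymethoxy)-6,8-bis(3-methylbut-2-en-1-yl)chroman-4-one | O=C1C[C@@H](c2cc(CC=C(C)C)c(OC)c(OCOC)c2)Oc2c(CC=C(C)C)c(OCOC)c(CC=C(C)C)c(OCOC)c12 | intermediate
17 | isoamoritin | COc1c(O)cc([C@@H]2CC(=O)c3c(O)c(CC=C(C)C)c(O)c(CC=C(C)C)c3O2)cc1CC=C(C)C | target

**Count**

Total step count: 11. Longest linear sequence: 9 steps (steps 3 to 11, from 5).

**Steps most likely to fail**

Step 8. Three things may go wrong.
- Facial selection inside the ion pair may be poor, which would lower the enantiomeric purity at C2.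
- Addition may be slow, because the 4'-methoxy group is flanked on both sides and donates less than in a simple 4-methoxystyrene.
- Slow addition would give time for capture of the oxocarbenium ion by prenyl alkenes, styrene oligomerisation or loss of MOM groups.

The fallback uses known chemistry and sets out from 4, 10 and 11. The three components are combined with Sc(OTf)3 (5 mol%) in CH2Cl2 at 0 °C, the established racemic Lewis acid version of the cycloaddition, to give racemic 4-methoxyflavan F1 (C4 epimers taken on together). Solvolysis as in step 9 should give racemic flavan-4-ol F2, and Dess–Martin oxidation as in step 10 should give racemic flavanone F3. F3 is then resolved kinetically by asymmetric transfer hydrogenation (Noyori–Ikariya type; RuCl(p-cymene)[(R,R)-TsDPEN], HCO2H/Et3N, EtOAc, rt, run just past half conversion). By the usual sense of this catalyst the (2R)-ketone should be reduced to the (2R,4R)-cis-flavan-4-ol F4, and the unreduced (2S)-ketone is separated by chromatography. The fallback comes back to the route at 16; the catalyst antipode is used if the fast-reacting enantiomer proves to be the other one.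

Step 1. O-alkylation, a second alkylation at an already substituted carbon (gem-diprenyl dienones) and incomplete second C-alkylation may leave little of the 3,5-diprenyl compound. The fallback sets out from 1 and installs the prenyl groups by cross-coupling. Bis-MOM protection (MOMCl, iPr2NEt, CH2Cl2) should give 2-hydroxy-4,6-bis(methoxymethoxy)benzaldehyde F5. Iodination of both activated positions (NIS, 2.2 equiv, DMF, 0 °C → rt) should give 2-hydroxy-3,5-diiodo-4,6-bis(methoxymethoxy)benzaldehyde F6. A double Stille coupling with Bu3SnCH2CH=CMe2 (Pd(PPh3)4, DMF, 90 °C) then comes back to the route at 4.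

Step 9. Loss of H3 from the C4 cation (E1) to a flav-3-ene may compete with capture by water, and over-long exposure may start to remove MOM groups. The fallback sets out from 14 and replaces solvolysis plus alcohol oxidation by direct hydride abstraction. DDQ (1.2 equiv) in CH2Cl2/pH 7 buffer at 0 °C should oxidise the C4–H of the benzylic methyl ether to the methoxy oxocarbenium ion, which water converts to the ketone. This comes back to the route at 16 and skips 15; no new compound is made (F0). It is held in reserve because the prenyl CH2 groups may also be attacked by the quinone.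

**Further compounds**

F1 | step 8 | racemic 4-methoxy-2-[4-methoxy-3-(methoxymethoxy)-5-(3-methylbut-2-en-1-yl)phenyl]-5,7-bis(methoxymethoxy)-6,8-bis(3-methylbut-2-en-1-yl)chromane, C4 epimers | COC1CC(c2cc(CC=C(C)C)c(OC)c(OCOC)c2)Oc2c(CC=C(C)C)c(OCOC)c(CC=C(C)C)c(OCOC)c12
F2 | step 8 | racemic 2-[4-methoxy-3-(methoxymethoxy)-5-(3-methylbut-2-en-1-yl)phenyl]-5,7-bis(methoxymethoxy)-6,8-bis(3-methylbut-2-en-1-yl)chroman-4-ol, C4 epimers | OC1CC(c2cc(CC=C(C)C)c(OC)c(OCOC)c2)Oc2c(CC=C(C)C)c(OCOC)c(CC=C(C)C)c(OCOC)c12
F3 | step 8 | racemic 2-[4-methoxy-3-(methoxymethoxy)-5-(3-methylbut-2-en-1-yl)phenyl]-5,7-bis(methoxymethoxy)-6,8-bis(3-methylbut-2-en-1-yl)chroman-4-one | O=C1CC(c2cc(CC=C(C)C)c(OC)c(OCOC)c2)Oc2c(CC=C(C)C)c(OCOC)c(CC=C(C)C)c(OCOC)c12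
F4 | step 8 | (2R,4R)-2-[4-methoxy-3-(methoxymethoxy)-5-(3-methylbut-2-en-1-yl)phenyl]-5,7-bis(methoxymethoxy)-6,8-bis(3-methylbut-2-en-1-yl)chroman-4-ol (2,4-cis) | O[C@@H]1C[C@H](c2cc(CC=C(C)C)c(OC)c(OCOC)c2)Oc2c(CC=C(C)C)c(OCOC)c(CC=C(C)C)c(OCOC)c12
F5 | step 1 | 2-hydroxy-4,6-bis(methoxymethoxy)benzaldehyde | O=Cc1c(O)cc(OCOC)cc1OCOC
F6 | step 1 | 2-hydroxy-3,5-diiodo-4,6-bis(methoxymethoxy)benzaldehyde | O=Cc1c(O)c(I)c(OCOC)c(I)c1OCOC
F0 | step 9 | none | none
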